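## Analysis of the target

Grevirobstol B (18) is a 22-membered macrocycle in which two phenolic rings are joined twice: once through a diaryl ether oxygen and once through an unbranched tether of sixteen methylene carbons, C1 to C16. Ring A, the monohydroxy ring, is 1,3,5-substituted, with C1 of the tether at position 1, the ether oxygen at position 3 and a free hydroxyl at position 5. Ring B carries the ether oxygen at position 1, C16 at position 2 and hydroxyls at positions 4 and 6, so its ether carbon is flanked on both sides and the ring is a 1,2,4-trioxygenated arene. The molecule has no stereocentre, and a ring this large and flexible is not expected to hold a stable chiral conformation, so no stereocontrol is needed. The sensitive part is ring B, which as a free hydroxyquinol-type phenol oxidises easily to a quinone; the three hydroxyls are therefore kept as methyl ethers until the last step. The difficulty is twofold: a large ring must be closed through a tether that has no functional group to use as a handle, and a sterically shielded diaryl ether must be made. The strategy rests on the fact that C1 to C16 are all methylenes, so any unsaturation in the tether can be erased by hydrogenation; C11 to C14 can therefore be carried as a 1,3-diyne whose central bond C12–C13 comes from oxidative coupling of two terminal alkynes. The carbon count then fixes the arms: a twelve-carbon dodec-11-ynyl arm (C1–C12) on ring A and a four-carbon but-3-ynyl arm (C13–C16) on ring B.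

## Retrosynthetic reasoning

**18 from 17.** The three O–methyl bonds are cut last. Methyl ethers are the only protection needed; they survive every earlier step and fall together under a boron Lewis acid, at a stage where no alkyne remains that could add hydrogen halide.

**17 from 16.** Eight C–H bonds at C11 to C14 are removed, turning the saturated tether into the 1,3-diyne of 16. The forward reaction is an exhaustive hydrogenation, and since every intermediate alkene ends as a methylene no geometry matters.

**16 from 15.** The C12–C13 bond is cut. It is the one tether bond that can be made by oxidatively joining two identical, unreactive end groups, and it lies far from both rings. It also divides the tether into a four-carbon arm (one propargylation of a benzylic carbon) and a twelve-carbon arm (a ten-carbon alkenyl bromide plus an acetylene). The gain is an acyclic diaryl ether, 15, with two independently built arms. The forward reaction must couple the two alkyne ends within one molecule and not between molecules.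

**15 from 14.** Two C–Si bonds are cut. The long-arm alkyne is carried with a triisopropylsilyl cap, which should survive hydroboration, palladium and copper catalysis, hydride reduction and an organolithium. The cap also removes the acidic alkyne hydrogen that would otherwise quench the carbanion 13. The short-arm alkyne arrives with the trimethylsilyl cap of 12. One fluoride treatment removes both.

**14 from 11 and 12.** The C15–C16 bond is cut. The benzylic bromide 11 supplies C16 as the electrophile, and the propargylic carbanion 13, made from 12, supplies C13 to C15. The silyl group of 13 steers alkylation to the propargylic terminus.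

**11 from 10 from 9.** These are functional-group changes at C16: bromomethyl back to hydroxymethyl back to formyl. The formyl group of 9 serves twice: it becomes C16, and before that it activates the neighbouring carbon–bromine bond of 8.

**9 from 7 and 8.** The ether bond between the oxygen and position 1 of ring B is cut. An intermolecular Ullmann etherification makes this hindered bond early, on small robust partners and with the help of the ortho formyl group, so the macrocyclisation does not have to overcome this hindrance.

**7 from 4 and 5.** The bond between C1 and ring A is cut. Hydroboration of the terminal alkene of 4 gives the alkylborane 6, which is coupled with 5 in a B-alkyl Suzuki–Miyaura reaction. In 5 the two oxygens of ring A are already differentiated, which avoids a selective mono-demethylation in the presence of an alkyne. An alkylborane, unlike a Grignard reagent, also tolerates the free phenol.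

**4 from 1 and 2.** The C10–C11 bond is cut: the acetylide 3, made from 1, is alkylated by the primary bromide 2. The two acetylenic carbons of 1 become C11 and C12, the ten carbons of 2 become C1 to C10, and the vinyl group of 2 later supplies C1 and C2.

## Alternatives that were turned down

**Alternative 1:** The ring would be opened at the ether bond between the oxygen and position 1 of ring B, with the two hydroxyl-bearing carbons of ring B carried as formyl carbons.
- **Forward key step:** a phenoxide of the open-chain fluoro dialdehyde A1 displaces fluoride under dilute carbonate conditions and gives the macrocyclic dialdehyde A2. A two-fold Dakin-type oxidation with hydrolysis would then turn both formyl groups into hydroxyls and give 18.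
- **For it:** the fluoride is activated by an ortho and a para formyl group, so ring closure is a fast, irreversible polar step without metal. Ring A is a symmetric resorcinol, so either hydroxyl gives the same ring and nothing on ring A needs protection. The hindered ether bond is formed under better activation than in the intermolecular Ullmann coupling of the chosen route; on this point the alternative is stronger.
- **Against it:** A1 has the whole sixteen-carbon chain between two arenes, joined without any help from ring closure. It must be joined while two aldehydes and a labile aryl fluoride are present or masked, which costs acetal protection and extra steps. A2 still has a free phenoxide on ring A that can attack a second molecule. The end game puts a peracid onto a molecule with an electron-rich free phenol and creates the oxidation-prone hydroxyquinol ring B under oxidising conditions.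
- **Comparison:** in place of the better-activated ether formation, the chosen route offers a tether built from two short arms made from purchasable pieces, methyl-ether protection of every oxygen to the last step, and no oxidant after ring closure.

**Alternative 2:** Ring A is removed altogether. Its six carbons are traced back to a cyclobutenone bearing the tether at its position 3 and to the two carbons of an aryl ethynyl ether on ring B, so ring A and the 22-membered ring form together.
- **Forward key step:** heating A3 at high dilution opens the cyclobutenone to a vinylketene, which adds across the ynol ether in a [2+2] reaction. The 2-vinylcyclobutenone opens again, and the dienylketene closes by 6π electrocyclisation and tautomerises to the phenol A4. One demethylation of A4 gives 18.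
- **For it:** no reagent is needed and the 1,3,5 pattern is set with complete regiocontrol (hydroxyl from the ketene carbonyl, aryloxy from the ynol ether, alkyl from the cyclobutenone). The ring A hydroxyl is formed free and differentiated, and only one step follows the key step. On atom economy and on step count after ring closure it is stronger.
- **Against it:** the benzannulation is known as a bimolecular reaction run concentrated with excess alkyne; a macrocyclising version at high dilution, where vinylketene dimerisation competes, has no close counterpart. A3 holds two sensitive functions, an ynol ether on a doubly flanked phenol oxygen and a cyclobutenone, and both must be installed late on a long-chain substrate.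
- **Comparison:** the chosen route gives up the elegance of building ring A and accepts one more step after closure. In exchange its ring closure belongs to a reaction class established for large rings, and its precursor 15 is robust and simply made.

**Alternative 3:** The ring is opened at the ether bond between the oxygen and position 3 of ring A, with ring A carried in reduced form as a cyclohexenone.
- **Forward key step:** the ring B phenoxide of A5 adds to the 3-chloroenone and chloride is expelled, giving the racemic vinylogous ester A6. Dehydrogenation of the cyclohexenone would give A4, and demethylation would give 18.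
- **For it:** addition–elimination at a vinylogous acid chloride runs at room temperature without metal, so the hindered oxygen is arylated under milder conditions than an Ullmann coupling; on this point it is stronger. The ring A hydroxyl emerges free.
- **Against it:** the chloroenone is hydrolytically labile and must be generated at the end of a long linear sequence, next to a phenol that has to be unmasked without touching it. The aromatisation must dehydrogenate a macrocyclic aryloxy enone in the presence of the electron-rich ring B without cleaving the vinylogous ester. Both steps after the key step are then uncertain, where the chosen route ends with a hydrogenation and a demethylation.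
- **Comparison:** the chosen route buys both rings as arenes, needs no oxidation-state adjustment of ring A, and leaves only the macrocyclisation as the uncertain step.

Key step: step 8

Remark: tether carbons are numbered C1 (on ring A) to C16 (on ring B); compounds 1, 2, 5, 8 and 12 are taken to be purchasable.

## Route

Step 1
Reactants: 1 ethynyltriisopropylsilane; 2 10-bromodec-1-ene
Product: 4 (dodec-11-en-1-yn-1-yl)triisopropylsilane, via lithium (triisopropylsilyl)acetylide 3 (not isolated)
Conditions: n-BuLi, THF, −78 → 0 °C; then 2, DMPU, 0 °C → rt
Reagents that add atoms: none
Why: SN2 alkylation of a lithium acetylide by a primary bromide in a dipolar cosolvent forms C10–C11 and joins the two acetylenic carbons of 1 to the ten carbons of 2, giving the twelve-carbon enyne chain. The silyl cap prevents a second alkylation and the remote terminal alkene is inert to the acetylide.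

Step 2
Reactants: 4 (dodec-11-en-1-yn-1-yl)triisopropylsilane; 5 3-bromo-5-methoxyphenol
Product: 7 3-methoxy-5-[12-(triisopropylsilyl)dodec-11-yn-1-yl]phenol, via B-alkyl-9-BBN borane 6 (not isolated)
Conditions: 9-BBN, THF, 0 °C → rt; then 5, PdCl2(dppf) (5 mol %), aq. K3PO4, DMF, 60 °C
Reagents that add atoms: none
Why: Anti-Markovnikov hydroboration of the terminal alkene (9-BBN reacts far more slowly with the hindered silylalkyne) followed by B-alkyl Suzuki–Miyaura coupling at the zerovalent palladium formed in situ joins C1 to ring A. The phenol is carried as its phenoxide with extra base, and the triisopropylsilyl alkyne should withstand the aqueous phosphate.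

Step 3
Reactants: 7 3-methoxy-5-[12-(triisopropylsilyl)dodec-11-yn-1-yl]phenol; 8 2-bromo-3,5-dimethoxybenzaldehyde
Product: 9 3,5-dimethoxy-2-{3-methoxy-5-[12-(triisopropylsilyl)dodec-11-yn-1-yl]phenoxy}benzaldehyde
Conditions: CuI (20 mol %), N,N-dimethylglycine hydrochloride (60 mol %), Cs2CO3, 1,4-dioxane, 100 °C
Reagents that add atoms: none
Why: Ligand-accelerated Ullmann diaryl ether synthesis; the ortho formyl group activates the flanked carbon–bromine bond of 8, only 8 carries a halide so self-coupling is excluded, and the silylalkyne and the non-enolisable aldehyde should be inert to carbonate.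

Step 4
Reactants: 9 3,5-dimethoxy-2-{3-methoxy-5-[12-(triisopropylsilyl)dodec-11-yn-1-yl]phenoxy}benzaldehyde
Product: 10 (3,5-dimethoxy-2-{3-methoxy-5-[12-(triisopropylsilyl)dodec-11-yn-1-yl]phenoxy}phenyl)methanol
Conditions: NaBH4, MeOH/THF, 0 °C
Reagents that add atoms: none
Why: Borohydride reduction of an aryl aldehyde to the benzylic alcohol; nothing else in the molecule is reducible under these conditions.

Step 5
Reactants: 10 (3,5-dimethoxy-2-{3-methoxy-5-[12-(triisopropylsilyl)dodec-11-yn-1-yl]phenoxy}phenyl)methanol
Product: 11 {12-[3-(2-(bromomethyl)-4,6-dimethoxyphenoxy)-5-methoxyphenyl]dodec-1-yn-1-yl}triisopropylsilane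
Conditions: CBr4, PPh3, CH2Cl2, 0 °C
Reagents that add atoms: carbon tetrabromide, BrC(Br)(Br)Br
Why: Appel bromination of a primary benzylic alcohol under neutral conditions, which spares the aryl ethers and the silylalkyne; the bromide is used without storage.

Step 6
Reactants: 11 {12-[3-(2-(bromomethyl)-4,6-dimethoxyphenoxy)-5-methoxyphenyl]dodec-1-yn-1-yl}triisopropylsilane; 12 1-(trimethylsilyl)propyne
Product: 14 {12-[3-(4,6-dimethoxy-2-(4-(trimethylsilyl)but-3-yn-1-yl)phenoxy)-5-methoxyphenyl]dodec-1-yn-1-yl}triisopropylsilane, via 3-(trimethylsilyl)prop-2-ynyllithium 13 (not isolated)
Conditions: 12, n-BuLi, THF, −78 °C; then 11, −78 → −20 °C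
Reagents that add atoms: none
Why: Alkylation of a silyl-stabilised propargyllithium by a benzylic bromide forms C15–C16; the trimethylsilyl group directs attack to the propargylic terminus, and because the long-arm alkyne is capped there is no acidic hydrogen to quench the carbanion.

Step 7
Reactants: 14 {12-[3-(4,6-dimethoxy-2-(4-(trimethylsilyl)but-3-yn-1-yl)phenoxy)-5-methoxyphenyl]dodec-1-yn-1-yl}triisopropylsilane
Product: 15 1-(but-3-yn-1-yl)-2-[3-(dodec-11-yn-1-yl)-5-methoxyphenoxy]-3,5-dimethoxybenzene
Conditions: Bu4NF, THF, 0 °C → rt
Reagents that add atoms: none
Why: Fluoride-induced protodesilylation removes both alkynyl silyl groups in one operation; aryl ethers and the methylene chains are untouched.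

Step 8
Reactants: 15 1-(but-3-yn-1-yl)-2-[3-(dodec-11-yn-1-yl)-5-methoxyphenoxy]-3,5-dimethoxybenzene
Product: 16 macrocyclic 1,3-diyne: tri-O-methyl-11,12,13,14-tetradehydrogrevirobstol B (22-membered ring, C11≡C12–C13≡C14)
Conditions: Cu(OAc)2 (10 equiv), pyridine, 60 °C, 15 added by syringe pump over about 20 h, final concentration about 1 mM
Reagents that add atoms: none
Why: Pyridine-assisted deprotonation turns both terminal alkynes of 15 into copper acetylides; two equivalents of divalent copper oxidise them, and the sp carbons C12 and C13 are joined, probably within a dinuclear copper acetylide, with release of monovalent copper. The closest known reaction type is the Eglinton (Glaser-type) macrocyclisation of α,ω-diynes with Cu(OAc)2 in pyridine. The 22-membered ring closes by end-to-end union of the two arms; the six atoms C10 to C15 become a nearly linear rod that a ring of this size should hold without strain, and an sp carbon offers no elimination pathway. No stereocentre is formed. The one selectivity needed is ring closure over intermolecular coupling, which slow addition into a large excess of Cu(OAc)2 should secure by keeping the stationary concentration of uncoupled diyne very low. Both alkynes are unactivated alkyl acetylenes of equal reactivity, so no chemoselectivity question arises, and the methyl ethers and the diaryl ether are inert to Cu(OAc)2 in pyridine.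

Step 9
Reactants: 16 macrocyclic 1,3-diyne
Product: 17 tri-O-methylgrevirobstol B
Conditions: H2 (1 atm), palladium on carbon (Pd/C, 10 %), EtOAc, rt
Reagents that add atoms: none
Why: Exhaustive catalytic hydrogenation converts the diyne into four methylenes; aryl methyl ethers and the diaryl ether are not hydrogenolysed at ambient pressure.

Step 10
Reactants: 17 tri-O-methylgrevirobstol B
Product: 18 grevirobstol B
Conditions: BBr3, CH2Cl2, −78 °C → rt; then H2O, work-up under argon
Reagents that add atoms: none
Why: Lewis-acid cleavage of the three aryl methyl ethers (bromide attacks the methyl group of the boron-complexed ether); the diaryl ether has no alkyl carbon to attack and should survive, and with no alkyne left hydrogen bromide has nothing to add to.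

## Compound list

1 | ethynyltriisopropylsilane | C#C[Si](C(C)C)(C(C)C)C(C)C | starting material
2 | 10-bromodec-1-ene | C=CCCCCCCCCBr | starting material
3 | lithium (triisopropylsilyl)acetylide | [Li]C#C[Si](C(C)C)(C(C)C)C(C)C | intermediate
4 | (dodec-11-en-1-yn-1-yl)triisopropylsilane | C=CCCCCCCCCC#C[Si](C(C)C)(C(C)C)C(C)C | intermediate
5 | 3-bromo-5-methoxyphenol | COc1cc(O)cc(Br)c1 | starting material
6 | 9-[12-(triisopropylsilyl)dodec-11-yn-1-yl]-9-borabicyclo[3.3.1]nonane | CC(C)[Si](C(C)C)(C(C)C)C#CCCCCCCCCCCB1C2CCCC1CCC2 | intermediate
7 | 3-methoxy-5-[12-(triisopropylsilyl)dodec-11-yn-1-yl]phenol | COc1cc(O)cc(CCCCCCCCCCC#C[Si](C(C)C)(C(C)C)C(C)C)c1 | intermediate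
8 | 2-bromo-3,5-dimethoxybenzaldehyde | COc1cc(OC)c(Br)c(C=O)c1 | starting material
9 | 3,5-dimethoxy-2-{3-methoxy-5-[12-(triisopropylsilyl)dodec-11-yn-1-yl]phenoxy}benzaldehyde | COc1cc(CCCCCCCCCCC#C[Si](C(C)C)(C(C)C)C(C)C)cc(Oc2c(C=O)cc(OC)cc2OC)c1 | intermediate
10 | (3,5-dimethoxy-2-{3-methoxy-5-[12-(triisopropylsilyl)dodec-11-yn-1-yl]phenoxy}phenyl)methanol | COc1cc(CCCCCCCCCCC#C[Si](C(C)C)(C(C)C)C(C)C)cc(Oc2c(CO)cc(OC)cc2OC)c1 | intermediate
11 | {12-[3-(2-(bromomethyl)-4,6-dimethoxyphenoxy)-5-methoxyphenyl]dodec-1-yn-1-yl}triisopropylsilane | COc1cc(CCCCCCCCCCC#C[Si](C(C)C)(C(C)C)C(C)C)cc(Oc2c(CBr)cc(OC)cc2OC)c1 | intermediate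
12 | 1-(trimethylsilyl)propyne | CC#C[Si](C)(C)C | starting material
13 | 3-(trimethylsilyl)prop-2-ynyllithium | [Li]CC#C[Si](C)(C)C | intermediate
14 | {12-[3-(4,6-dimethoxy-2-(4-(trimethylsilyl)but-3-yn-1-yl)phenoxy)-5-methoxyphenyl]dodec-1-yn-1-yl}triisopropylsilane | COc1cc(CCCCCCCCCCC#C[Si](C(C)C)(C(C)C)C(C)C)cc(Oc2c(CCC#C[Si](C)(C)C)cc(OC)cc2OC)c1 | intermediate
15 | 1-(but-3-yn-1-yl)-2-[3-(dodec-11-yn-1-yl)-5-methoxyphenoxy]-3,5-dimethoxybenzene | COc1cc(CCCCCCCCCCC#C)cc(Oc2c(CCC#C)cc(OC)cc2OC)c1 | intermediate
16 | macrocyclic 1,3-diyne, tri-O-methyl-11,12,13,14-tetradehydrogrevirobstol B | COc1cc2cc(c1)Oc1c(OC)cc(OC)cc1CCC#CC#CCCCCCCCCCC2 | intermediate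
17 | tri-O-methylgrevirobstol B | COc1cc2cc(c1)Oc1c(OC)cc(OC)cc1CCCCCCCCCCCCCCCC2 | intermediate
18 | grevirobstol B | Oc1cc2cc(c1)Oc1c(O)cc(O)cc1CCCCCCCCCCCCCCCC2 | target

## Step count and least certain steps

Total: 10 steps. Longest linear sequence: 10 steps (1 or 2 to 18); compounds 5, 8 and 12 enter this line as purchased pieces.

**Step 8 (key step).** The most likely failure is intermolecular coupling outrunning ring closure, because the effective molarity of two ends on a long flexible tether is low; cyclic dimer and linear oligomers would then accumulate irreversibly. The fallback closes the ring by a reversible reaction, in which oligomers can be funnelled back to the strain-free monomeric ring. It sets out from 11. Copper-catalysed coupling with pent-4-enylmagnesium bromide (Li2CuCl4 cat., THF) should give the hex-5-enyl silylalkyne F1. Bu4NF should free the terminal alkyne F2. Semi-hydrogenation (H2, Pd/CaCO3 poisoned with Pb(OAc)2, quinoline), stopped after one equivalent of hydrogen, should give the diene F3, with dodec-11-enyl and hex-5-enyl arms; the alkyne binds the poisoned surface far more strongly than the alkene already present, which should therefore be spared. Ring-closing olefin metathesis at high dilution (second-generation Grubbs catalyst, RuCl2(=CHPh)(PCy3)(H2IMes), CH2Cl2, 40 °C) should give the macrocyclic C11=C12 alkene F4 as an E/Z mixture with the full sixteen-carbon tether. Hydrogenation over palladium on carbon brings it back to the route at 17.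

**Step 3.** Oxidative addition of copper at a carbon–bromine bond flanked by a formyl and a methoxy group may be slow, so that protodebromination of 8 and decay of the catalyst take over. The fallback replaces copper catalysis by nucleophilic aromatic substitution: 7 is heated with 2-fluoro-3,5-dimethoxybenzaldehyde F5 and Cs2CO3 in DMSO. The ortho formyl group stabilises the Meisenheimer intermediate and fluoride is the leaving group. This sets out from 7 and returns at 9.

**Step 2.** The phenoxide of 5 makes the aryl bromide electron-rich and can bind palladium, so oxidative addition may lag behind protodeboronation of 6. The fallback moves the differentiation of the ring A oxygens to after the coupling. It sets out from 4: borane 6 is coupled in the same way with 1-bromo-3,5-dimethoxybenzene F6 to give 1,3-dimethoxy-5-[12-(triisopropylsilyl)dodec-11-yn-1-yl]benzene F7. One methyl ether is then cleaved with NaSEt in DMF at 130 °C; the phenoxide formed protects the second ether, and the hindered silylalkyne should resist thiolate. This returns at 7.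

**Step 6.** The ambident propargyl anion may attack partly through its allenyl terminus, and bromine–lithium exchange at the benzylic bromide may lead to bibenzyl-type coupling. The fallback builds C13 to C15 stepwise from 11. Alkylation with lithiated acetonitrile (LiCH2CN, THF, −78 °C) should give the propanenitrile F8. Reduction with iBu2AlH and hydrolysis should give the propanal F9. Homologation with dimethyl (1-diazo-2-oxopropyl)phosphonate and K2CO3 in MeOH (Ohira–Bestmann) should give the but-3-ynyl compound F10, which still carries the triisopropylsilyl cap. Bu4NF then returns it to the route at 15.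

## Further compounds

F1 | step 8 | {12-[3-(2-(hex-5-en-1-yl)-4,6-dimethoxyphenoxy)-5-methoxyphenyl]dodec-1-yn-1-yl}triisopropylsilane | COc1cc(CCCCCCCCCCC#C[Si](C(C)C)(C(C)C)C(C)C)cc(Oc2c(CCCCC=C)cc(OC)cc2OC)c1
F2 | step 8 | 2-[3-(dodec-11-yn-1-yl)-5-methoxyphenoxy]-1-(hex-5-en-1-yl)-3,5-dimethoxybenzene | COc1cc(CCCCCCCCCCC#C)cc(Oc2c(CCCCC=C)cc(OC)cc2OC)c1
F3 | step 8 | 2-[3-(dodec-11-en-1-yl)-5-methoxyphenoxy]-1-(hex-5-en-1-yl)-3,5-dimethoxybenzene | COc1cc(CCCCCCCCCCC=C)cc(Oc2c(CCCCC=C)cc(OC)cc2OC)c1
F4 | step 8 | macrocyclic C11=C12 alkene, tri-O-methyl-11,12-didehydrogrevirobstol B (E/Z mixture) | COc1cc2cc(c1)Oc1c(OC)cc(OC)cc1CCCCC=CCCCCCCCCCC2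
F5 | step 3 | 2-fluoro-3,5-dimethoxybenzaldehyde | COc1cc(OC)c(F)c(C=O)c1
F6 | step 2 | 1-bromo-3,5-dimethoxybenzene | COc1cc(Br)cc(OC)c1
F7 | step 2 | 1,3-dimethoxy-5-[12-(triisopropylsilyl)dodec-11-yn-1-yl]benzene | COc1cc(OC)cc(CCCCCCCCCCC#C[Si](C(C)C)(C(C)C)C(C)C)c1
F8 | step 6 | 3-(3,5-dimethoxy-2-{3-methoxy-5-[12-(triisopropylsilyl)dodec-11-yn-1-yl]phenoxy}phenyl)propanenitrile | COc1cc(CCCCCCCCCCC#C[Si](C(C)C)(C(C)C)C(C)C)cc(Oc2c(CCC#N)cc(OC)cc2OC)c1
F9 | step 6 | 3-(3,5-dimethoxy-2-{3-methoxy-5-[12-(triisopropylsilyl)dodec-11-yn-1-yl]phenoxy}phenyl)propanal | COc1cc(CCCCCCCCCCC#C[Si](C(C)C)(C(C)C)C(C)C)cc(Oc2c(CCC=O)cc(OC)cc2OC)c1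
F10 | step 6 | {12-[3-(2-(but-3-yn-1-yl)-4,6-dimethoxyphenoxy)-5-methoxyphenyl]dodec-1-yn-1-yl}triisopropylsilane | COc1cc(CCCCCCCCCCC#C[Si](C(C)C)(C(C)C)C(C)C)cc(Oc2c(CCC#C)cc(OC)cc2OC)c1
A1 | alternative 1 | 4-fluoro-5-[16-(3,5-dihydroxyphenyl)hexadecyl]benzene-1,3-dicarbaldehyde | Oc1cc(O)cc(CCCCCCCCCCCCCCCCc2cc(C=O)cc(C=O)c2F)c1
A2 | alternative 1 | macrocyclic diaryl ether dialdehyde | Oc1cc2cc(c1)Oc1c(C=O)cc(C=O)cc1CCCCCCCCCCCCCCCC2
A3 | alternative 2 | 3-{16-[2-(ethynyloxy)-3,5-dimethoxyphenyl]hexadecyl}cyclobut-2-en-1-one | COc1cc(OC)c(OC#C)c(CCCCCCCCCCCCCCCCC2=CC(=O)C2)c1
A4 | alternative 2 | grevirobstol B with both ring B hydroxyls as methyl ethers | Oc1cc2cc(c1)Oc1c(OC)cc(OC)cc1CCCCCCCCCCCCCCCC2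
A5 | alternative 3 | 3-chloro-5-[16-(2-hydroxy-3,5-dimethoxyphenyl)hexadecyl]cyclohex-2-en-1-one (racemic) | COc1cc(OC)c(O)c(CCCCCCCCCCCCCCCCC2CC(Cl)=CC(=O)C2)c1
A6 | alternative 3 | macrocyclic aryl vinylogous ester (racemic) | COc1cc(OC)c2c(c1)CCCCCCCCCCCCCCCCC1CC(=CC(=O)C1)O2
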